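**Plan**

1. Locants: rings A and E are the outer guaiacyl rings, ring B is the aryl ring on the C4 benzyl group of lactone ring C, ring D is the aryl ring on the C3 benzyl group; C7, C8, C9 are the benzylic carbinol, the ring-bound methine and the CH2OH carbon of a side chain. TBS, TIPS, TES = tert-butyldimethylsilyl, triisopropylsilyl, triethylsilyl.
2. Cuts: ring D C5–C8 and ring B C5–C8 (each back to an aryl (E)-1-methylallyl ether whose O–C bond comes from a Mitsunobu union), the two C9 hydroxymethyl groups (from propenyl groups), the lactone C3–CH2(ring D) bond (enolate benzylation), and the C7–alkyne bond of each side-chain building block.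
3. Enabling feature: in rings B and D the phenolic oxygen on C4 is flanked by OMe on C3 and by the side chain on C5, and C1 carries the benzylic CH2. An O-bound allyl unit can therefore migrate by [3,3] shift only to C5, the carbon that must carry C8.
4. Forward order: side-chain alcohols 9 and 16 (steps 1–9); lactone ring C (steps 10–12); ring B arm (steps 13–16); benzylation to the trans-lactone (steps 17–18); ring D arm by etherification, rearrangement and olefin cleavage (steps 19–22); desilylation (step 23).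
5. Stereochemistry: C7 (S) in both arms from catalyst-controlled alkynylation; C8 from (R)- or (S)-but-3-yn-2-ol through Mitsunobu inversion and 1,3-chirality transfer (8S on ring B, 8R on ring D); lactone C4 (S) from asymmetric hydrogenation and C3 (S) from trans-selective alkylation.

Key step: step 21

Remark: the (3S,4S) lactone core is antipodal to the common natural dibenzylbutyrolactone series, and the two arms are diastereomeric (7S,8S on ring B; 7S,8R on ring D). The core is therefore made by asymmetric synthesis and the arms are installed one after the other from epimeric building blocks. CIP descriptors at C7 and C8 change along the route with substituent priorities; the SMILES give the spatial arrangement.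

**Route**

Step 1
Reactants: 1 vanillin
Product: 2 3-methoxy-4-(triisopropylsilyloxy)benzaldehyde
Conditions: TIPSCl, imidazole, DMF, rt
Reagents that add atoms: triisopropylsilyl chloride, CC(C)[Si](Cl)(C(C)C)C(C)C
Why: Imidazole-promoted O-silylation of the phenol; the bulky TIPS ether should survive the hydride, enolate and thermal steps and fall to fluoride at the end.

Step 2
Reactants: 3 (R)-but-3-yn-2-ol
Product: 4 (R)-(but-3-yn-2-yloxy)triethylsilane
Conditions: TESCl, imidazole, CH2Cl2, 0 °C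
Reagents that add atoms: triethylsilyl chloride, CC[Si](Cl)(CC)CC
Why: O-Silylation that leaves the stereocenter untouched; the TES ether is an acid-labile placeholder removable beside TBS and aryl TIPS ethers.

Step 3
Reactants: 2 3-methoxy-4-(triisopropylsilyloxy)benzaldehyde; 4 (R)-(but-3-yn-2-yloxy)triethylsilane
Product: 6 (1R,4R)-1-[3-methoxy-4-(triisopropylsilyloxy)phenyl]-4-(triethylsilyloxy)pent-2-yn-1-ol, via zinc acetylide 5 (not isolated)
Conditions: 4 (2 equiv), Et2Zn (2 equiv), toluene, reflux; then (S)-BINOL (20 mol %), Ti(OiPr)4 (50 mol %), 2, Et2O, rt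
Reagents that add atoms: none
Why: Catalytic enantioselective alkynylzinc addition to an aromatic aldehyde under BINOL–Ti(OiPr)4 control; (S)-BINOL is expected, by analogy with related additions, to deliver the alkynyl group to the Si face whatever the remote silyloxy center, giving the (R)-propargylic carbinol whose spatial arrangement is C7 (S) of the target.

Step 4
Reactants: 6 (1R,4R)-propargylic alcohol
Product: 7 (1S,4R,2E)-1-[3-methoxy-4-(triisopropylsilyloxy)phenyl]-4-(triethylsilyloxy)pent-2-en-1-ol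
Conditions: NaAlH2(OCH2CH2OMe)2, THF, 0 °C to rt
Reagents that add atoms: none
Why: Hydroxyl-directed trans-hydroalumination of a propargylic alcohol followed by protonolysis should give only the (E)-allylic alcohol; both stereocenters are untouched (the C1 descriptor changes only because alkenyl now ranks below aryl).

Step 5
Reactants: 7 (1S,4R,2E)-allylic alcohol
Product: 9 (2R,5S,3E)-5-(tert-butyldimethylsilyloxy)-5-[3-methoxy-4-(triisopropylsilyloxy)phenyl]pent-3-en-2-ol, via bis-silyl ether 8 (not isolated)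
Conditions: TBSOTf, 2,6-lutidine, CH2Cl2, −78 °C; aqueous wash and solvent exchange; then PPTS, MeOH/CH2Cl2, 0 °C
Reagents that add atoms: tert-butyldimethylsilyl triflate, CC(C)(C)[Si](C)(C)OS(=O)(=O)C(F)(F)F
Why: Silyl triflate silylation of the benzylic alcohol, then selective acid methanolysis of the much more labile TES ether, frees only the methyl carbinol needed for etherification.

Step 6
Reactants: 10 (S)-but-3-yn-2-ol
Product: 11 (S)-(but-3-yn-2-yloxy)triethylsilane
Conditions: TESCl, imidazole, CH2Cl2, 0 °C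
Reagents that add atoms: triethylsilyl chloride, CC[Si](Cl)(CC)CC
Why: O-Silylation as in step 2, in the antipodal series.

Step 7
Reactants: 2 3-methoxy-4-(triisopropylsilyloxy)benzaldehyde; 11 (S)-(but-3-yn-2-yloxy)triethylsilane
Product: 13 (1R,4S)-1-[3-methoxy-4-(triisopropylsilyloxy)phenyl]-4-(triethylsilyloxy)pent-2-yn-1-ol, via zinc acetylide 12 (not isolated)
Conditions: 11 (2 equiv), Et2Zn (2 equiv), toluene, reflux; then (S)-BINOL (20 mol %), Ti(OiPr)4 (50 mol %), 2, Et2O, rt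
Reagents that add atoms: none
Why: The same catalyst-controlled asymmetric alkynylation as in step 3, again expected to set the aryl carbinol by Si-face addition.

Step 8
Reactants: 13 (1R,4S)-propargylic alcohol
Product: 14 (1S,4S,2E)-1-[3-methoxy-4-(triisopropylsilyloxy)phenyl]-4-(triethylsilyloxy)pent-2-en-1-ol
Conditions: NaAlH2(OCH2CH2OMe)2, THF, 0 °C to rt
Reagents that add atoms: none
Why: Hydroxyl-directed trans-hydroalumination as in step 4, giving the (E)-olefin with both centers intact.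

Step 9
Reactants: 14 (1S,4S,2E)-allylic alcohol
Product: 16 (2S,5S,3E)-5-(tert-butyldimethylsilyloxy)-5-[3-methoxy-4-(triisopropylsilyloxy)phenyl]pent-3-en-2-ol, via bis-silyl ether 15 (not isolated)
Conditions: TBSOTf, 2,6-lutidine, CH2Cl2, −78 °C; aqueous wash and solvent exchange; then PPTS, MeOH/CH2Cl2, 0 °C
Reagents that add atoms: tert-butyldimethylsilyl triflate, CC(C)(C)[Si](C)(C)OS(=O)(=O)C(F)(F)F
Why: Silylation, then selective TES methanolysis as in step 5.

Step 10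
Reactants: 17 4-(benzyloxy)-3-methoxybenzaldehyde; 18 dimethyl succinate
Product: 19 (E)-4-[4-(benzyloxy)-3-methoxyphenyl]-3-(methoxycarbonyl)but-3-enoic acid
Conditions: NaOMe, MeOH, reflux; then aq. HCl
Reagents that add atoms: none
Why: Stobbe condensation (aldol addition, lactonization and eliminative ring opening) should give the (E)-arylidene half-ester with the free acid on the CH2 arm.

Step 11
Reactants: 19 (E)-arylidene succinic half-ester
Product: 21 (S)-4-(4-hydroxy-3-methoxyphenyl)-3-(methoxycarbonyl)butanoic acid, via benzyl ether acid 20 (not isolated)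
Conditions: [Rh(cod)((R,R)-Et-DuPhos)]BF4 (1 mol %), NaOMe (10 mol %), H2 (5 bar), MeOH, rt; then 10% Pd/C, H2 (1 bar), rt
Reagents that add atoms: none
Why: Rhodium–bisphospholane asymmetric hydrogenation of an itaconate-type half-ester, in which the carboxylate chelates the metal; the (R,R)-ligand is expected by analogy to give the (S)-benzylsuccinate (future lactone C4), and Pd-catalysed hydrogenolysis then removes the benzyl ether in the same pot.

Step 12
Reactants: 21 (S)-phenol acid ester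
Product: 23 (S)-4-(4-hydroxy-3-methoxybenzyl)dihydrofuran-2(3H)-one, via hydroxy acid 22 (not isolated)
Conditions: KOH (2 equiv), EtOH, 0 °C; CaCl2, NaBH4, −10 °C to rt; then 3 M HCl, rt
Reagents that add atoms: none
Why: Calcium borohydride reduces the methyl ester but not the carboxylate, and acidification closes the γ-lactone (ring C) by intramolecular esterification without touching the stereocenter.

Step 13
Reactants: 23 (S)-4-(4-hydroxy-3-methoxybenzyl)dihydrofuran-2(3H)-one; 9 (2R,5S,3E)-alcohol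
Product: 24 (S)-4-{3-methoxy-4-[((2S,5S,3E)-5-OTBS-5-[3-methoxy-4-(OTIPS)phenyl]pent-3-en-2-yl)oxy]benzyl}dihydrofuran-2(3H)-one
Conditions: PPh3, DIAD, toluene, 0 °C to rt
Reagents that add atoms: none
Why: Mitsunobu etherification: the phenol displaces the activated secondary allylic alcohol by SN2 with inversion, turning the (2R)-carbinol into the (S)-aryl ether, while the bulky silyloxybenzyl group at the far olefin terminus disfavours SN2′ attack.

Step 14
Reactants: 24 ring B aryl allyl ether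
Product: 26 (S)-4-{4-hydroxy-3-methoxy-5-[(1S,2R,3E)-1-OTBS-1-[3-methoxy-4-(OTIPS)phenyl]pent-3-en-2-yl]benzyl}dihydrofuran-2(3H)-one, via dienone 25 (not isolated)
Conditions: N,N-diethylaniline, 175 °C, sealed tube, argon
Reagents that add atoms: none
Why: Aromatic Claisen rearrangement ([3,3]) followed by enolization; ring B C5 is the only free ortho position, and the chair with the methyl group pseudo-equatorial should carry the (S)-ether configuration to C8 (the 8S arrangement of the target) while leaving an (E)-propenyl group.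

Step 15
Reactants: 26 ring B propenyl phenol
Product: 28 (S)-4-{4-hydroxy-3-[(1S,2S)-1-OTBS-3-hydroxy-1-[3-methoxy-4-(OTIPS)phenyl]propan-2-yl]-5-methoxybenzyl}dihydrofuran-2(3H)-one, via aldehyde 27 (not isolated)
Conditions: O3, CH2Cl2/MeOH (3:1), −78 °C (Sudan Red 7B end point); then NaBH4, −78 to 0 °C
Reagents that add atoms: ozone, [O-][O+]=O
Why: Ozonolysis of the only olefin with borohydride work-up; the α-aryl aldehyde is reduced as it is released (and is masked as a lactol by the neighbouring phenol), so C8 should not epimerize, and metering ozone against the dye should spare the arenes.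

Step 16
Reactants: 28 ring B phenol diol
Product: 29 (S)-4-{4-OTBS-3-[(1S,2S)-1,3-bis(OTBS)-1-[3-methoxy-4-(OTIPS)phenyl]propan-2-yl]-5-methoxybenzyl}dihydrofuran-2(3H)-one
Conditions: TBSOTf (2.5 equiv), 2,6-lutidine, CH2Cl2, 0 °C
Reagents that add atoms: tert-butyldimethylsilyl triflate, CC(C)(C)[Si](C)(C)OS(=O)(=O)C(F)(F)F
Why: Silyl triflate silylation of the primary alcohol and the hindered phenol, so that no acidic O–H remains for the enolate step.

Step 17
Reactants: 30 [4-(benzyloxy)-3-methoxyphenyl]methanol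
Product: 31 1-(benzyloxy)-4-(bromomethyl)-2-methoxybenzene
Conditions: PBr3, Et2O, 0 °C
Reagents that add atoms: phosphorus tribromide, BrP(Br)Br
Why: Conversion of a benzylic alcohol into the bromide through its phosphite ester (SN2).

Step 18
Reactants: 29 silylated ring B lactone; 31 benzylic bromide
Product: 33 (3S,4S)-3-[4-(benzyloxy)-3-methoxybenzyl]-4-{4-OTBS-3-[(1S,2S)-1,3-bis(OTBS)-1-[3-methoxy-4-(OTIPS)phenyl]propan-2-yl]-5-methoxybenzyl}dihydrofuran-2(3H)-one, via lithium enolate 32 (not isolated)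
Conditions: LiN(SiMe3)2, THF, −78 °C; then 31, −78 to −40 °C
Reagents that add atoms: none
Why: Lactone enolate alkylation in which the bromide approaches anti to the C4 benzyl group, setting C3 (S) and the trans-3,4 relationship.

Step 19
Reactants: 33 trans-lactone benzyl ether
Product: 34 (3S,4S)-3-(4-hydroxy-3-methoxybenzyl)-4-{4-OTBS-3-[(1S,2S)-1,3-bis(OTBS)-1-[3-methoxy-4-(OTIPS)phenyl]propan-2-yl]-5-methoxybenzyl}dihydrofuran-2(3H)-one
Conditions: H2 (1 bar), 10% Pd/C, EtOAc, rt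
Reagents that add atoms: none
Why: Hydrogenolysis of the aryl benzyl ether; the silyl ethers (including the benzylic one) and the lactone are not expected to react under neutral conditions, and no olefin is present at this stage.

Step 20
Reactants: 34 ring D phenol; 16 (2S,5S,3E)-alcohol
Product: 35 ring D aryl ether: 34 carrying on the ring D phenol oxygen the (2R,5S,3E)-5-OTBS-5-[3-methoxy-4-(OTIPS)phenyl]pent-3-en-2-yl group
Conditions: PPh3, DIAD, toluene, 0 °C to rt
Reagents that add atoms: none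
Why: Mitsunobu etherification with SN2 inversion turns the (2S)-carbinol into the (R)-aryl ether; the ring D phenol is the only free hydroxyl.

Step 21
Reactants: 35 ring D aryl (E)-1-methylallyl ether
Product: 37 ring D phenol carrying at C5 the (1S,2S,3E)-1-OTBS-1-[3-methoxy-4-(OTIPS)phenyl]pent-3-en-2-yl group, via dienone 36 (not isolated)
Conditions: N,N-diethylaniline, 175 °C, sealed tube, argon
Reagents that add atoms: none
Why: Heating the (R)-configured ether in a non-ionizing amine should trigger a concerted suprafacial [3,3]-sigmatropic (aromatic Claisen) shift in which the O–C bond breaks as ring D C5 bonds to the far allyl terminus, giving dienone 36, which enolizes to the phenol. The closest known reaction type is the thermal ortho-Claisen rearrangement of optically active aryl (E)-1-methylalk-2-enyl ethers with 1,3-chirality transfer. No ring is closed; the six-membered array exists only as the chair transition state. The new stereocenter C8 is controlled by the ether carbinol set in step 20: the chair with the methyl group and the (E)-olefin substituent both pseudo-equatorial delivers C5 to one allyl face, translating the (R)-ether into the 8R arrangement of the target and leaving an (E)-propenyl group, while the C7 silyloxy center is carried through untouched and, in an (E)-olefin, should exert only a weak bias. The step needs ortho-regioselectivity and facial selectivity: C5 is the only open ortho position (C3 bears OMe, C1 is alkylated), the diequatorial chair is favoured over the axial-methyl chair and the boat, and the basic medium should suppress ionization of the benzylic silyl ether and cyclization of the new phenol onto C7.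

Step 22
Reactants: 37 ring D propenyl phenol
Product: 39 ring D phenol carrying at C5 the (1S,2R)-1-OTBS-3-hydroxy-1-[3-methoxy-4-(OTIPS)phenyl]propan-2-yl group, via aldehyde 38 (not isolated)
Conditions: O3, CH2Cl2/MeOH (3:1), −78 °C (Sudan Red 7B end point); then NaBH4, −78 to 0 °C
Reagents that add atoms: ozone, [O-][O+]=O
Why: Ozonolysis with borohydride work-up as in step 15; the propenyl group is the only olefin and the α-aryl aldehyde is reduced as it forms, so C8 should be retained.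

Step 23
Reactants: 39 hexasilylated precursor
Product: 40 (3S,4S)-3-{4-hydroxy-3-[(1S,2R)-1,3-dihydroxy-1-(4-hydroxy-3-methoxyphenyl)propan-2-yl]-5-methoxybenzyl}-4-{4-hydroxy-3-[(1S,2S)-1,3-dihydroxy-1-(4-hydroxy-3-methoxyphenyl)propan-2-yl]-5-methoxybenzyl}dihydrofuran-2(3H)-one
Conditions: n-Bu4NF, AcOH (1:1), THF, 0 °C to rt
Reagents that add atoms: none
Why: Fluoride-induced cleavage of all six silyl ethers (four TBS, two TIPS); acetic acid buffering should keep the medium near neutral so that the p-hydroxybenzylic alcohols neither ionize nor cyclize onto the ortho phenols and the trans-lactone stays closed.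

**Compound list**

1 | vanillin | COc1cc(C=O)ccc1O | starting material
2 | 3-methoxy-4-(triisopropylsilyloxy)benzaldehyde | COc1cc(C=O)ccc1O[Si](C(C)C)(C(C)C)C(C)C | intermediate
3 | (R)-but-3-yn-2-ol | C[C@@H](O)C#C | starting material
4 | (R)-(but-3-yn-2-yloxy)triethylsilane | C[C@@H](O[Si](CC)(CC)CC)C#C | intermediate
5 | ethyl[(3R)-3-(triethylsilyloxy)but-1-yn-1-yl]zinc (not isolated) | CC[Zn]C#C[C@@H](C)O[Si](CC)(CC)CC | intermediate
6 | (1R,4R)-1-[3-methoxy-4-(triisopropylsilyloxy)phenyl]-4-(triethylsilyloxy)pent-2-yn-1-ol | COc1cc([C@@H](O)C#C[C@@H](C)O[Si](CC)(CC)CC)ccc1O[Si](C(C)C)(C(C)C)C(C)C | intermediate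
7 | (1S,4R,2E)-1-[3-methoxy-4-(triisopropylsilyloxy)phenyl]-4-(triethylsilyloxy)pent-2-en-1-ol | COc1cc([C@@H](O)/C=C/[C@@H](C)O[Si](CC)(CC)CC)ccc1O[Si](C(C)C)(C(C)C)C(C)C | intermediate
8 | (1S,4R,2E)-1-OTBS-4-OTES-1-[3-methoxy-4-(OTIPS)phenyl]pent-2-ene (not isolated) | COc1cc([C@@H](O[Si](C)(C)C(C)(C)C)/C=C/[C@@H](C)O[Si](CC)(CC)CC)ccc1O[Si](C(C)C)(C(C)C)C(C)C | intermediate
9 | (2R,5S,3E)-5-(tert-butyldimethylsilyloxy)-5-[3-methoxy-4-(triisopropylsilyloxy)phenyl]pent-3-en-2-ol | COc1cc([C@@H](O[Si](C)(C)C(C)(C)C)/C=C/[C@@H](C)O)ccc1O[Si](C(C)C)(C(C)C)C(C)C | intermediate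
10 | (S)-but-3-yn-2-ol | C[C@H](O)C#C | starting material
11 | (S)-(but-3-yn-2-yloxy)triethylsilane | C[C@H](O[Si](CC)(CC)CC)C#C | intermediate
12 | ethyl[(3S)-3-(triethylsilyloxy)but-1-yn-1-yl]zinc (not isolated) | CC[Zn]C#C[C@H](C)O[Si](CC)(CC)CC | intermediate
13 | (1R,4S)-1-[3-methoxy-4-(triisopropylsilyloxy)phenyl]-4-(triethylsilyloxy)pent-2-yn-1-ol | COc1cc([C@@H](O)C#C[C@H](C)O[Si](CC)(CC)CC)ccc1O[Si](C(C)C)(C(C)C)C(C)C | intermediate
14 | (1S,4S,2E)-1-[3-methoxy-4-(triisopropylsilyloxy)phenyl]-4-(triethylsilyloxy)pent-2-en-1-ol | COc1cc([C@@H](O)/C=C/[C@H](C)O[Si](CC)(CC)CC)ccc1O[Si](C(C)C)(C(C)C)C(C)C | intermediate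
15 | (1S,4S,2E)-1-OTBS-4-OTES-1-[3-methoxy-4-(OTIPS)phenyl]pent-2-ene (not isolated) | COc1cc([C@@H](O[Si](C)(C)C(C)(C)C)/C=C/[C@H](C)O[Si](CC)(CC)CC)ccc1O[Si](C(C)C)(C(C)C)C(C)C | intermediate
16 | (2S,5S,3E)-5-(tert-butyldimethylsilyloxy)-5-[3-methoxy-4-(triisopropylsilyloxy)phenyl]pent-3-en-2-ol | COc1cc([C@@H](O[Si](C)(C)C(C)(C)C)/C=C/[C@H](C)O)ccc1O[Si](C(C)C)(C(C)C)C(C)C | intermediate
17 | 4-(benzyloxy)-3-methoxybenzaldehyde | COc1cc(C=O)ccc1OCc1ccccc1 | starting material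
18 | dimethyl succinate | COC(=O)CCC(=O)OC | starting material
19 | (E)-4-[4-(benzyloxy)-3-methoxyphenyl]-3-(methoxycarbonyl)but-3-enoic acid | COC(=O)/C(CC(=O)O)=C/c1ccc(OCc2ccccc2)c(OC)c1 | intermediate
20 | (S)-4-[4-(benzyloxy)-3-methoxyphenyl]-3-(methoxycarbonyl)butanoic acid (not isolated) | COC(=O)[C@H](CC(=O)O)Cc1ccc(OCc2ccccc2)c(OC)c1 | intermediate
21 | (S)-4-(4-hydroxy-3-methoxyphenyl)-3-(methoxycarbonyl)butanoic acid | COC(=O)[C@H](CC(=O)O)Cc1ccc(O)c(OC)c1 | intermediate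
22 | (S)-3-(hydroxymethyl)-4-(4-hydroxy-3-methoxyphenyl)butanoic acid (not isolated) | OC[C@H](CC(=O)O)Cc1ccc(O)c(OC)c1 | intermediate
23 | (S)-4-(4-hydroxy-3-methoxybenzyl)dihydrofuran-2(3H)-one | COc1cc(C[C@@H]2COC(=O)C2)ccc1O | intermediate
24 | ring B aryl ether, (S)-lactone with the (2S,5S,3E)-5-OTBS-5-aryl-pent-3-en-2-yl group on the phenol oxygen | COc1cc(C[C@@H]2COC(=O)C2)ccc1O[C@@H](C)/C=C/[C@H](O[Si](C)(C)C(C)(C)C)c1ccc(O[Si](C(C)C)(C(C)C)C(C)C)c(OC)c1 | intermediate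
25 | ortho-dienone tautomer of 26 (6-alkyl-2-methoxycyclohexa-2,4-dien-1-one form, ring sp3 carbon unassigned; not isolated) | COC1=CC(C[C@@H]2COC(=O)C2)=CC([C@@H](/C=C/C)[C@H](O[Si](C)(C)C(C)(C)C)c2ccc(O[Si](C(C)C)(C(C)C)C(C)C)c(OC)c2)C1=O | intermediate
26 | (S)-4-{4-hydroxy-3-methoxy-5-[(1S,2R,3E)-1-OTBS-1-[3-methoxy-4-(OTIPS)phenyl]pent-3-en-2-yl]benzyl}dihydrofuran-2(3H)-one | COc1cc([C@@H](O[Si](C)(C)C(C)(C)C)[C@H](/C=C/C)c2cc(C[C@@H]3COC(=O)C3)cc(OC)c2O)ccc1O[Si](C(C)C)(C(C)C)C(C)C | intermediate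
27 | (2R,3S)-3-OTBS-2-{2-hydroxy-3-methoxy-5-[((S)-5-oxotetrahydrofuran-3-yl)methyl]phenyl}-3-[3-methoxy-4-(OTIPS)phenyl]propanal (not isolated) | COc1cc([C@@H](O[Si](C)(C)C(C)(C)C)[C@H](C=O)c2cc(C[C@@H]3COC(=O)C3)cc(OC)c2O)ccc1O[Si](C(C)C)(C(C)C)C(C)C | intermediate
28 | (S)-4-{4-hydroxy-3-[(1S,2S)-1-OTBS-3-hydroxy-1-[3-methoxy-4-(OTIPS)phenyl]propan-2-yl]-5-methoxybenzyl}dihydrofuran-2(3H)-one | COc1cc([C@@H](O[Si](C)(C)C(C)(C)C)[C@H](CO)c2cc(C[C@@H]3COC(=O)C3)cc(OC)c2O)ccc1O[Si](C(C)C)(C(C)C)C(C)C | intermediate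
29 | (S)-4-{4-OTBS-3-[(1S,2S)-1,3-bis(OTBS)-1-[3-methoxy-4-(OTIPS)phenyl]propan-2-yl]-5-methoxybenzyl}dihydrofuran-2(3H)-one | COc1cc([C@@H](O[Si](C)(C)C(C)(C)C)[C@H](CO[Si](C)(C)C(C)(C)C)c2cc(C[C@@H]3COC(=O)C3)cc(OC)c2O[Si](C)(C)C(C)(C)C)ccc1O[Si](C(C)C)(C(C)C)C(C)C | intermediate
30 | [4-(benzyloxy)-3-methoxyphenyl]methanol | COc1cc(CO)ccc1OCc1ccccc1 | starting material
31 | 1-(benzyloxy)-4-(bromomethyl)-2-methoxybenzene | COc1cc(CBr)ccc1OCc1ccccc1 | intermediate
32 | lithium enolate of lactone 29 (not isolated) | [Li+].COc1cc([C@@H](O[Si](C)(C)C(C)(C)C)[C@H](CO[Si](C)(C)C(C)(C)C)c2cc(C[C@@H]3COC([O-])=C3)cc(OC)c2O[Si](C)(C)C(C)(C)C)ccc1O[Si](C(C)C)(C(C)C)C(C)C | intermediate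
33 | (3S,4S)-trans-lactone with ring D as 4-benzyloxy-3-methoxyphenyl and ring B as in 29 | COc1cc([C@@H](O[Si](C)(C)C(C)(C)C)[C@H](CO[Si](C)(C)C(C)(C)C)c2cc(C[C@@H]3COC(=O)[C@H]3Cc3cc(OC)c(OCc4ccccc4)cc3)cc(OC)c2O[Si](C)(C)C(C)(C)C)ccc1O[Si](C(C)C)(C(C)C)C(C)C | intermediate
34 | (3S,4S)-trans-lactone with ring D as 4-hydroxy-3-methoxyphenyl and ring B as in 29 | COc1cc([C@@H](O[Si](C)(C)C(C)(C)C)[C@H](CO[Si](C)(C)C(C)(C)C)c2cc(C[C@@H]3COC(=O)[C@H]3Cc3cc(OC)c(O)cc3)cc(OC)c2O[Si](C)(C)C(C)(C)C)ccc1O[Si](C(C)C)(C(C)C)C(C)C | intermediate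
35 | ring D aryl ether of 34 with the (2R,5S,3E)-5-OTBS-5-[3-methoxy-4-(OTIPS)phenyl]pent-3-en-2-yl group on oxygen | COc1cc([C@@H](O[Si](C)(C)C(C)(C)C)[C@H](CO[Si](C)(C)C(C)(C)C)c2cc(C[C@@H]3COC(=O)[C@H]3Cc3cc(OC)c(O[C@H](C)/C=C/[C@H](O[Si](C)(C)C(C)(C)C)c4ccc(O[Si](C(C)C)(C(C)C)C(C)C)c(OC)c4)cc3)cc(OC)c2O[Si](C)(C)C(C)(C)C)ccc1O[Si](C(C)C)(C(C)C)C(C)C | intermediate
36 | ortho-dienone tautomer of 37 (ring D as 6-alkyl-2-methoxycyclohexa-2,4-dien-1-one, ring sp3 carbon unassigned; not isolated) | COc1cc([C@@H](O[Si](C)(C)C(C)(C)C)[C@H](CO[Si](C)(C)C(C)(C)C)c2cc(C[C@@H]3COC(=O)[C@H]3CC3=CC([C@H](/C=C/C)[C@H](O[Si](C)(C)C(C)(C)C)c4ccc(O[Si](C(C)C)(C(C)C)C(C)C)c(OC)c4)C(=O)C(OC)=C3)cc(OC)c2O[Si](C)(C)C(C)(C)C)ccc1O[Si](C(C)C)(C(C)C)C(C)C | intermediate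
37 | ring D phenol with the (1S,2S,3E)-1-OTBS-1-[3-methoxy-4-(OTIPS)phenyl]pent-3-en-2-yl group at C5, ring B as in 29 | COc1cc([C@@H](O[Si](C)(C)C(C)(C)C)[C@H](CO[Si](C)(C)C(C)(C)C)c2cc(C[C@@H]3COC(=O)[C@H]3Cc3cc(OC)c(O)c([C@H](/C=C/C)[C@H](O[Si](C)(C)C(C)(C)C)c4ccc(O[Si](C(C)C)(C(C)C)C(C)C)c(OC)c4)c3)cc(OC)c2O[Si](C)(C)C(C)(C)C)ccc1O[Si](C(C)C)(C(C)C)C(C)C | intermediate
38 | ring D (2S,3S)-3-OTBS-3-aryl-2-arylpropanal derived from 37 (not isolated) | COc1cc([C@@H](O[Si](C)(C)C(C)(C)C)[C@H](CO[Si](C)(C)C(C)(C)C)c2cc(C[C@@H]3COC(=O)[C@H]3Cc3cc(OC)c(O)c([C@H](C=O)[C@H](O[Si](C)(C)C(C)(C)C)c4ccc(O[Si](C(C)C)(C(C)C)C(C)C)c(OC)c4)c3)cc(OC)c2O[Si](C)(C)C(C)(C)C)ccc1O[Si](C(C)C)(C(C)C)C(C)C | intermediate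
39 | ring D phenol with the (1S,2R)-1-OTBS-3-hydroxy-1-[3-methoxy-4-(OTIPS)phenyl]propan-2-yl group at C5, ring B as in 29 | COc1cc([C@@H](O[Si](C)(C)C(C)(C)C)[C@H](CO[Si](C)(C)C(C)(C)C)c2cc(C[C@@H]3COC(=O)[C@H]3Cc3cc(OC)c(O)c([C@H](CO)[C@H](O[Si](C)(C)C(C)(C)C)c4ccc(O[Si](C(C)C)(C(C)C)C(C)C)c(OC)c4)c3)cc(OC)c2O[Si](C)(C)C(C)(C)C)ccc1O[Si](C(C)C)(C(C)C)C(C)C | intermediate
40 | CNP0113972.1 | COc1cc([C@@H](O)[C@H](CO)c2cc(C[C@@H]3COC(=O)[C@H]3Cc3cc(OC)c(O)c([C@H](CO)[C@H](O)c4ccc(O)c(OC)c4)c3)cc(OC)c2O)ccc1O | target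

**Count and risks**

Total step count: 23 steps. Longest linear sequence: 14 steps (steps 1, 3, 4, 5, 13–16 and 18–23, from vanillin 1).

Step 21 (key rearrangement). What may go wrong: leakage through the axial-methyl chair or a boat, or an opposing influence of the C7 silyloxy center, so that C8 forms with poor facial selectivity; prolonged heating may also ionize the benzylic silyl ether or eliminate the ether to a diene. Fallback (auxiliary-controlled aldol in place of chirality transfer; sets out from phenol 34 and comes back at target 40): 34 is O-allylated (allyl bromide, K2CO3, acetone) to the ring D allyl ether F1, which rearranges without any stereochemical demand (N,N-diethylaniline, 190 °C) to the C5-allyl phenol F2. Silylation (TBSOTf, 2,6-lutidine) gives the aryl silyl ether F3, ozonolysis with PPh3 work-up gives the arylacetaldehyde F4, and Pinnick oxidation (NaClO2, NaH2PO4, 2-methylbut-2-ene) gives the arylacetic acid F5. Activation as the mixed pivalic anhydride and acylation of lithiated (S)-4-benzyloxazolidin-2-one gives the imide F6. An Evans syn-aldol reaction (n-Bu2BOTf, i-Pr2NEt, CH2Cl2, −78 to 0 °C, then aldehyde 2) gives the aldol adduct F7, with C8 and C7 both set by the auxiliary in the (7S,8R) sense. NaBH4 in THF/H2O removes the auxiliary reductively to the 1,3-diol F8, and buffered n-Bu4NF as in step 23 gives 40.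

Step 22 (olefin cleavage). What may go wrong: competitive attack of ozone on the free phenol and the electron-rich aryl ethers, or enolization of the α-aryl aldehyde before it is reduced. Fallback (phenol capping and two-stage osmium/periodate cleavage in place of ozone; sets out from 37 and comes back at 40): 37 is silylated (TBSOTf, 2,6-lutidine) to the ring D silyl ether F10. Dihydroxylation (OsO4 cat., N-methylmorpholine N-oxide, acetone/H2O) gives the diol F11 as a mixture at the two new carbinols. Glycol cleavage (NaIO4, THF/pH 7 buffer) gives the aldehyde F12, which is reduced at once (NaBH4, MeOH, 0 °C) to the primary alcohol F13. Buffered n-Bu4NF as in step 23 gives 40.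

Step 20 (etherification). What may go wrong: ionization of the allylic oxyphosphonium intermediate, leading to SN2′ ether, elimination to a diene or partial loss of configuration at the ether carbon. Fallback (palladium-catalysed allylic etherification with net retention in place of SN2 inversion; sets out from alcohol 9 and phenol 34 and comes back at 35): the epimeric alcohol 9 is converted (ClCO2Me, pyridine, CH2Cl2, 0 °C) into the allylic methyl carbonate F9. With Pd(PPh3)4 in THF, F9 ionizes with inversion and phenol 34 attacks the methyl-bearing allyl terminus, distal to the silyloxybenzyl carbon, with a second inversion (Tsuji–Trost O-allylation). The (2R)-carbonate should therefore give the (R)-aryl ether 35 with the (E)-olefin intact.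

**Further compounds**

F1 | step 21 | ring D allyl ether of 34 | COc1cc([C@@H](O[Si](C)(C)C(C)(C)C)[C@H](CO[Si](C)(C)C(C)(C)C)c2cc(C[C@@H]3COC(=O)[C@H]3Cc3cc(OC)c(OCC=C)cc3)cc(OC)c2O[Si](C)(C)C(C)(C)C)ccc1O[Si](C(C)C)(C(C)C)C(C)C
F2 | step 21 | ring D C5-allyl phenol | COc1cc([C@@H](O[Si](C)(C)C(C)(C)C)[C@H](CO[Si](C)(C)C(C)(C)C)c2cc(C[C@@H]3COC(=O)[C@H]3Cc3cc(OC)c(O)c(CC=C)c3)cc(OC)c2O[Si](C)(C)C(C)(C)C)ccc1O[Si](C(C)C)(C(C)C)C(C)C
F3 | step 21 | ring D C5-allyl aryl TBS ether | COc1cc([C@@H](O[Si](C)(C)C(C)(C)C)[C@H](CO[Si](C)(C)C(C)(C)C)c2cc(C[C@@H]3COC(=O)[C@H]3Cc3cc(OC)c(O[Si](C)(C)C(C)(C)C)c(CC=C)c3)cc(OC)c2O[Si](C)(C)C(C)(C)C)ccc1O[Si](C(C)C)(C(C)C)C(C)C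
F4 | step 21 | ring D arylacetaldehyde | COc1cc([C@@H](O[Si](C)(C)C(C)(C)C)[C@H](CO[Si](C)(C)C(C)(C)C)c2cc(C[C@@H]3COC(=O)[C@H]3Cc3cc(OC)c(O[Si](C)(C)C(C)(C)C)c(CC=O)c3)cc(OC)c2O[Si](C)(C)C(C)(C)C)ccc1O[Si](C(C)C)(C(C)C)C(C)C
F5 | step 21 | ring D arylacetic acid | COc1cc([C@@H](O[Si](C)(C)C(C)(C)C)[C@H](CO[Si](C)(C)C(C)(C)C)c2cc(C[C@@H]3COC(=O)[C@H]3Cc3cc(OC)c(O[Si](C)(C)C(C)(C)C)c(CC(=O)O)c3)cc(OC)c2O[Si](C)(C)C(C)(C)C)ccc1O[Si](C(C)C)(C(C)C)C(C)C
F6 | step 21 | N-(arylacetyl) (S)-4-benzyloxazolidin-2-one imide | COc1cc([C@@H](O[Si](C)(C)C(C)(C)C)[C@H](CO[Si](C)(C)C(C)(C)C)c2cc(C[C@@H]3COC(=O)[C@H]3Cc3cc(OC)c(O[Si](C)(C)C(C)(C)C)c(CC(=O)N4[C@@H](Cc5ccccc5)COC4=O)c3)cc(OC)c2O[Si](C)(C)C(C)(C)C)ccc1O[Si](C(C)C)(C(C)C)C(C)C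
F7 | step 21 | (2S,3S)-syn-aldol adduct of F6 with aldehyde 2 | COc1cc([C@@H](O[Si](C)(C)C(C)(C)C)[C@H](CO[Si](C)(C)C(C)(C)C)c2cc(C[C@@H]3COC(=O)[C@H]3Cc3cc(OC)c(O[Si](C)(C)C(C)(C)C)c([C@H](C(=O)N4[C@@H](Cc5ccccc5)COC4=O)[C@H](O)c4ccc(O[Si](C(C)C)(C(C)C)C(C)C)c(OC)c4)c3)cc(OC)c2O[Si](C)(C)C(C)(C)C)ccc1O[Si](C(C)C)(C(C)C)C(C)C
F8 | step 21 | ring D (1S,2R)-1,3-diol with ring D phenol as TBS ether | COc1cc([C@@H](O[Si](C)(C)C(C)(C)C)[C@H](CO[Si](C)(C)C(C)(C)C)c2cc(C[C@@H]3COC(=O)[C@H]3Cc3cc(OC)c(O[Si](C)(C)C(C)(C)C)c([C@H](CO)[C@H](O)c4ccc(O[Si](C(C)C)(C(C)C)C(C)C)c(OC)c4)c3)cc(OC)c2O[Si](C)(C)C(C)(C)C)ccc1O[Si](C(C)C)(C(C)C)C(C)C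
F9 | step 20 | methyl carbonate of alcohol 9 | COc1cc([C@@H](O[Si](C)(C)C(C)(C)C)/C=C/[C@@H](C)OC(=O)OC)ccc1O[Si](C(C)C)(C(C)C)C(C)C
F10 | step 22 | ring D aryl TBS ether of 37 | COc1cc([C@@H](O[Si](C)(C)C(C)(C)C)[C@H](CO[Si](C)(C)C(C)(C)C)c2cc(C[C@@H]3COC(=O)[C@H]3Cc3cc(OC)c(O[Si](C)(C)C(C)(C)C)c([C@H](/C=C/C)[C@H](O[Si](C)(C)C(C)(C)C)c4ccc(O[Si](C(C)C)(C(C)C)C(C)C)c(OC)c4)c3)cc(OC)c2O[Si](C)(C)C(C)(C)C)ccc1O[Si](C(C)C)(C(C)C)C(C)C
F11 | step 22 | vicinal diol from F10 (mixture at the two new carbinols) | COc1cc([C@@H](O[Si](C)(C)C(C)(C)C)[C@H](CO[Si](C)(C)C(C)(C)C)c2cc(C[C@@H]3COC(=O)[C@H]3Cc3cc(OC)c(O[Si](C)(C)C(C)(C)C)c([C@H](C(O)C(C)O)[C@H](O[Si](C)(C)C(C)(C)C)c4ccc(O[Si](C(C)C)(C(C)C)C(C)C)c(OC)c4)c3)cc(OC)c2O[Si](C)(C)C(C)(C)C)ccc1O[Si](C(C)C)(C(C)C)C(C)C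
F12 | step 22 | ring D α-aryl aldehyde with ring D phenol as TBS ether | COc1cc([C@@H](O[Si](C)(C)C(C)(C)C)[C@H](CO[Si](C)(C)C(C)(C)C)c2cc(C[C@@H]3COC(=O)[C@H]3Cc3cc(OC)c(O[Si](C)(C)C(C)(C)C)c([C@H](C=O)[C@H](O[Si](C)(C)C(C)(C)C)c4ccc(O[Si](C(C)C)(C(C)C)C(C)C)c(OC)c4)c3)cc(OC)c2O[Si](C)(C)C(C)(C)C)ccc1O[Si](C(C)C)(C(C)C)C(C)C
F13 | step 22 | ring D primary alcohol with ring D phenol as TBS ether | COc1cc([C@@H](O[Si](C)(C)C(C)(C)C)[C@H](CO[Si](C)(C)C(C)(C)C)c2cc(C[C@@H]3COC(=O)[C@H]3Cc3cc(OC)c(O[Si](C)(C)C(C)(C)C)c([C@H](CO)[C@H](O[Si](C)(C)C(C)(C)C)c4ccc(O[Si](C(C)C)(C(C)C)C(C)C)c(OC)c4)c3)cc(OC)c2O[Si](C)(C)C(C)(C)C)ccc1O[Si](C(C)C)(C(C)C)C(C)C
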